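**Strategy**

The cyclohexenone ring of megaphone carries oxygen at C1 and C4 on either side of the C2=C3 double bond, with the quaternary C6 beside the C1 carbonyl. That 1,4-dioxygenated ene pattern is the signature of the thermal ring expansion of a 4-alkenyl-4-hydroxycyclobutenone. Release of four-ring strain gives a dienylketene whose carbonyl carbon closes onto the fully substituted alkene terminus, forming the C1–C6 bond, the six-membered ring and the quaternary stereocentre in one operation. The precursor is a cyclobutenone whose alkenyl group already carries the allyl group, the protected syn side chain and a temporary silyl group that steers the facial selectivity. Reduction at C4, O-methylation and desilylation complete the route.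

Key step: step 8

Remarks: Ar = 3,4,5-trimethoxyphenyl; R* = (1R,2S)-1-(tert-butyldimethylsilyloxy)-1-Ar-propan-2-yl, attached through C2. Ring compounds 17–21 carry megaphone numbering (C1 ketone, C6 quaternary carbon). Allylzinc bromide and LiN(i-Pr)2 are taken as commercial solutions.

**Route**

Step 1
Reactants: 1 (S)-but-3-yn-2-ol
Product: 2 (S)-but-3-yn-2-yl methanesulfonate
Conditions: MsCl, Et3N, CH2Cl2, −78 to 0 °C
Reagents that add atoms: methanesulfonyl chloride, CS(=O)(=O)Cl
Why: O-sulfonylation of the secondary alcohol (mesylate formation) leaves the stereocentre untouched and installs the leaving group for the SN2′ step.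

Step 2
Reactants: 2 (S)-but-3-yn-2-yl methanesulfonate
Product: 3 (M)-tributyl(buta-1,2-dien-1-yl)stannane
Conditions: Bu3SnH, LiN(i-Pr)2, THF, 0 °C; CuBr·SMe2 (1 equiv), −78 °C; then 2, −78 °C
Reagents that add atoms: tributyltin hydride, CCCC[SnH](CCCC)CCCC
Why: anti SN2′ displacement of the propargylic mesylate by the stannylcopper reagent should convert the (S) centre into the (M) allene axis (Marshall allenylstannane synthesis).

Step 3
Reactants: 4 3,4,5-trimethoxybenzaldehyde; 3 (M)-tributyl(buta-1,2-dien-1-yl)stannane
Product: 5 (1R,2S)-2-methyl-1-(3,4,5-trimethoxyphenyl)but-3-yn-1-ol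
Conditions: BF3·OEt2 (1.2 equiv), CH2Cl2, −78 °C
Reagents that add atoms: none
Why: Lewis acid promoted SE2′ addition (Marshall propargylation) should attack the allene anti to tin, which returns the methyl-bearing centre as (S), and pass through an open transition state that gives the syn carbinol, hence (1R).

Step 4
Reactants: 5 (1R,2S)-2-methyl-1-(3,4,5-trimethoxyphenyl)but-3-yn-1-ol
Product: 7 tert-butyl(dimethyl){[(1R,2S)-2-methyl-1-(3,4,5-trimethoxyphenyl)-4-(trimethylsilyl)but-3-yn-1-yl]oxy}silane, via TBS ether 6 (not isolated)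
Conditions: n-BuLi (1.05 equiv), THF, −78 °C; TBSOTf, −78 to 0 °C; n-BuLi (1.1 equiv), −78 °C; Me3SiCl
Reagents that add atoms: tert-butyldimethylsilyl trifluoromethanesulfonate, CC(C)(C)[Si](C)(C)OS(=O)(=O)C(F)(F)F; chlorotrimethylsilane, C[Si](C)(C)Cl
Why: one-pot O- then C-silylation exploits the acidity order O–H before C(sp)–H, so the alkoxide is capped by TBSOTf and the acetylide by Me3SiCl without touching either stereocentre.

Step 5
Reactants: 7 tert-butyl(dimethyl){[(1R,2S)-2-methyl-1-(3,4,5-trimethoxyphenyl)-4-(trimethylsilyl)but-3-yn-1-yl]oxy}silane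
Product: 9 (E)-1-iodo-2-R*-1-(trimethylsilyl)penta-1,4-diene, via alkenylzinc bromide 8 (not isolated)
Conditions: allylzinc bromide (3 equiv), THF, 50 °C; then I2, −78 to 0 °C
Reagents that add atoms: allylzinc bromide, C=CC[Zn]Br; iodine, II
Why: syn allylzincation of the 1-silylalkyne (Negishi carbometalation) should place zinc on the silicon-bearing carbon and the allyl group on the carbon that becomes C6, and iodinolysis of the C–Zn bond proceeds with retention.

Step 6
Reactants: 10 1,2-bis(trimethylsilyloxy)cyclobut-1-ene
Product: 13 cyclobut-3-ene-1,2-dione, via cyclobutane-1,2-dione 11 (not isolated), via 3-bromocyclobutane-1,2-dione 12 (not isolated)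
Conditions: Br2 (2.0 equiv), pentane/CH2Cl2, −60 to 0 °C; then Et3N (2.1 equiv), Et2O, −40 °C; cold filtration, used at once as a THF solution
Reagents that add atoms: none
Why: bromine should cleave the bis(silyl) enediol ether to the 1,2-dione and then brominate its enol at C3, and amine-induced loss of HBr (α-bromination/dehydrobromination) gives the strained enedione.

Step 7
Reactants: 9 (E)-1-iodo-2-R*-1-(trimethylsilyl)penta-1,4-diene; 13 cyclobut-3-ene-1,2-dione
Product: 15 4-hydroxy-4-[(1Z)-2-R*-1-(trimethylsilyl)penta-1,4-dien-1-yl]cyclobut-2-en-1-one, via alkenyllithium 14 (not isolated)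
Conditions: t-BuLi (2.1 equiv), Et2O, −78 °C; cannulated into 13 (1.5 equiv), THF, −78 °C; aq. NH4Cl, −78 °C
Reagents that add atoms: none
Why: iodine–lithium exchange and 1,2-addition of the alkenyllithium to one of the two equivalent carbonyl groups should give the cyclobutenol as a mixture of carbinol epimers, which is harmless because this carbon becomes sp2 in step 8, as is any E/Z isomerisation of the α-silyl alkenyllithium.

Step 8
Reactants: 15 4-hydroxy-4-[(1Z)-2-R*-1-(trimethylsilyl)penta-1,4-dien-1-yl]cyclobut-2-en-1-one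
Product: 18 (6R)-6-allyl-6-R*-cyclohex-2-ene-1,4-dione, via dienylketene 16 (not isolated), via silyl dienol 17 (not isolated)
Conditions: toluene (0.01 M), PivOH (10 mol %), 80 °C, dark; then 1 M HCl, THF, 0 °C
Reagents that add atoms: none
Why: Heating should open the strained cyclobutenone by conrotatory 4π electrocyclic ring opening, with the hydroxyl group rotating outward and the alkenyl group inward, to give (Z)-dienylketene 16, whose ketene carbon C1 and fully substituted terminus C6 then join in a disrotatory 6π electrocyclisation that closes the six-membered carbocycle. This is the Moore rearrangement of 4-alkenyl-4-hydroxycyclobutenones, and closure onto a disubstituted terminus is the thermal reverse of the photochemical ring opening of 6,6-disubstituted cyclohexa-2,4-dienones. The new C6 stereocentre is controlled by A(1,3) strain between the C5 silyl group and the adjacent side-chain stereocentre: the allylic C–H lies in the diene plane toward silicon, the methyl group and the CH(OTBS)Ar branch flank the two faces, and C1 bonds anti to the bulky branch, which gives (6R); either geometry of the C5=C6 bond keeps a non-hydrogen group cis to the side chain, so both alkene isomers converge on the same face. The step needs outward rotation of the hydroxyl group, secured by its donor character, and it needs dienol 17 to tautomerise before its allyl group can undergo a [3,3] shift to C4, secured by the pivalic acid proton shuttle and the moderate temperature. Aqueous acid finally removes the C5 silyl group from the α-silyl ketone, leaving enedione 18 with the ring oxygens at C1 and C4.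

Step 9
Reactants: 18 (6R)-6-allyl-6-R*-cyclohex-2-ene-1,4-dione
Product: 19 (4R,6R)-6-allyl-4-hydroxy-6-R*-cyclohex-2-en-1-one
Conditions: (S)-1-methyl-3,3-diphenyltetrahydro-1H,3H-pyrrolo[1,2-c][1,3,2]oxazaborole (20 mol %), catecholborane (1.5 equiv), toluene, −78 °C
Reagents that add atoms: none
Why: Corey–Bakshi–Shibata reduction should select the C4 carbonyl (C1 is shielded by the quaternary C6) and deliver hydride under reagent control with the C2=C3 vinyl group as the large substituent to give the (4R) alcohol, while catecholborane leaves the enone and allyl double bonds alone.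

Step 10
Reactants: 19 (4R,6R)-6-allyl-4-hydroxy-6-R*-cyclohex-2-en-1-one
Product: 20 (4R,6R)-6-allyl-4-methoxy-6-R*-cyclohex-2-en-1-one
Conditions: MeI, Ag2O, 4 Å molecular sieves, CH2Cl2, 35 °C, dark
Reagents that add atoms: iodomethane, CI
Why: silver oxide mediated O-methylation (Williamson type, neutral conditions) should etherify the only free hydroxyl group without dienolate formation, so C4 keeps its configuration.

Step 11
Reactants: 20 (4R,6R)-6-allyl-4-methoxy-6-R*-cyclohex-2-en-1-one
Product: 21 megaphone, (4R,6R)-6-allyl-6-[(1R,2S)-1-hydroxy-1-(3,4,5-trimethoxyphenyl)propan-2-yl]-4-methoxycyclohex-2-en-1-one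
Conditions: HF·pyridine, pyridine, THF, 0 °C to rt
Reagents that add atoms: none
Why: buffered fluoride cleavage of the benzylic silyl ether should free the hydroxyl group under conditions too mild to affect the γ-methoxy enone or any stereocentre.

**Compound list**

1 | (S)-but-3-yn-2-ol | C#C[C@H](C)O | starting material
2 | (S)-but-3-yn-2-yl methanesulfonate | C#C[C@H](C)OS(C)(=O)=O | intermediate
3 | (M)-tributyl(buta-1,2-dien-1-yl)stannane (aR axis) | CCCC[Sn](CCCC)(CCCC)C([H])=[C@]=C([H])C | intermediate
4 | 3,4,5-trimethoxybenzaldehyde | COc1cc(C=O)cc(OC)c1OC | starting material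
5 | (1R,2S)-2-methyl-1-(3,4,5-trimethoxyphenyl)but-3-yn-1-ol | C#C[C@H](C)[C@@H](O)c1cc(OC)c(OC)c(OC)c1 | intermediate
6 | tert-butyldimethylsilyl ether of 5 | C#C[C@H](C)[C@@H](O[Si](C)(C)C(C)(C)C)c1cc(OC)c(OC)c(OC)c1 | intermediate
7 | tert-butyl(dimethyl){[(1R,2S)-2-methyl-1-(3,4,5-trimethoxyphenyl)-4-(trimethylsilyl)but-3-yn-1-yl]oxy}silane | C[Si](C)(C)C#C[C@H](C)[C@@H](O[Si](C)(C)C(C)(C)C)c1cc(OC)c(OC)c(OC)c1 | intermediate
8 | (E)-[2-R*-1-(trimethylsilyl)penta-1,4-dien-1-yl]zinc bromide, zinc cis to allyl | C=CC/C(=C(\[Zn]Br)[Si](C)(C)C)[C@H](C)[C@@H](O[Si](C)(C)C(C)(C)C)c1cc(OC)c(OC)c(OC)c1 | intermediate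
9 | (E)-1-iodo-2-R*-1-(trimethylsilyl)penta-1,4-diene, iodine cis to allyl | C=CC/C(=C(\I)[Si](C)(C)C)[C@H](C)[C@@H](O[Si](C)(C)C(C)(C)C)c1cc(OC)c(OC)c(OC)c1 | intermediate
10 | 1,2-bis(trimethylsilyloxy)cyclobut-1-ene | C[Si](C)(C)OC1=C(O[Si](C)(C)C)CC1 | starting material
11 | cyclobutane-1,2-dione | O=C1CCC1=O | intermediate
12 | 3-bromocyclobutane-1,2-dione | O=C1CC(Br)C1=O | intermediate
13 | cyclobut-3-ene-1,2-dione | O=C1C=CC1=O | intermediate
14 | (Z)-[2-R*-1-(trimethylsilyl)penta-1,4-dien-1-yl]lithium, lithium cis to allyl | C=CC/C(=C(\[Li])[Si](C)(C)C)[C@H](C)[C@@H](O[Si](C)(C)C(C)(C)C)c1cc(OC)c(OC)c(OC)c1 | intermediate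
15 | 4-hydroxy-4-[(1Z)-2-R*-1-(trimethylsilyl)penta-1,4-dien-1-yl]cyclobut-2-en-1-one, carbinol epimers | C=CC/C(=C(\C1(O)C=CC1=O)[Si](C)(C)C)[C@H](C)[C@@H](O[Si](C)(C)C(C)(C)C)c2cc(OC)c(OC)c(OC)c2 | intermediate
16 | (Z)-dienylketene: 4-hydroxy-6-R*-5-(trimethylsilyl)nona-1,3,5,8-tetraen-1-one, ketene CH and C5 cis | O=C=C/C=C(/O)\C(=C(/CC=C)[C@H](C)[C@@H](O[Si](C)(C)C(C)(C)C)c1cc(OC)c(OC)c(OC)c1)[Si](C)(C)C | intermediate
17 | (6R)-6-allyl-4-hydroxy-6-R*-5-(trimethylsilyl)cyclohexa-2,4-dien-1-one | C=CC[C@]1([C@H](C)[C@@H](O[Si](C)(C)C(C)(C)C)c2cc(OC)c(OC)c(OC)c2)C([Si](C)(C)C)=C(O)C=CC1=O | intermediate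
18 | (6R)-6-allyl-6-R*-cyclohex-2-ene-1,4-dione | C=CC[C@]1([C@H](C)[C@@H](O[Si](C)(C)C(C)(C)C)c2cc(OC)c(OC)c(OC)c2)CC(=O)C=CC1=O | intermediate
19 | (4R,6R)-6-allyl-4-hydroxy-6-R*-cyclohex-2-en-1-one | C=CC[C@]1([C@H](C)[C@@H](O[Si](C)(C)C(C)(C)C)c2cc(OC)c(OC)c(OC)c2)C[C@@H](O)C=CC1=O | intermediate
20 | (4R,6R)-6-allyl-4-methoxy-6-R*-cyclohex-2-en-1-one | C=CC[C@]1([C@H](C)[C@@H](O[Si](C)(C)C(C)(C)C)c2cc(OC)c(OC)c(OC)c2)C[C@@H](OC)C=CC1=O | intermediate
21 | megaphone | C=CC[C@]1([C@H](C)[C@@H](O)c2cc(OC)c(OC)c(OC)c2)C[C@@H](OC)C=CC1=O | target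

**Step count**

Total step count: 11. Longest linear sequence: 10 steps (steps 1, 2, 3, 4, 5, 7, 8, 9, 10, 11).

**Steps most likely to fail**

Step 8. The 6π closure onto the crowded, silyl-flanked terminus may be slow enough for the ketene to dimerise, or the dienol may suffer a [3,3] shift of its allyl group before it tautomerises. Facial selectivity at C6 may also be incomplete at 80 °C. The fallback is a charge-accelerated cascade that sets out from 9 and 13 and comes back at 18. The lithium alkoxide formed from alkenyllithium 14 and 13 would not be quenched but warmed from −78 to −20 °C. Oxyanion-accelerated ring opening (oxido group outward) and electrocyclisation should then give the lithium dienolate F1 at a temperature where neither the [3,3] shift nor ketene dimerisation competes. Aqueous HCl at 0 °C protonates F1 and removes the C5 silyl group to give 18.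

Step 5. Carbometalation of the α-branched silylalkyne may be sluggish or regiochemically unselective. The fallback is a silicon-free route that sets out from 5 and comes back at 18. Compound 5 would be silylated on oxygen only (TBSOTf, 2,6-lutidine) to give 6, which is isolated this time. Lewis acid catalysed trans-allylsilylation of the terminal alkyne (allyltrimethylsilane, HfCl4, CH2Cl2, 0 °C) should give the (Z)-vinylsilane F2 with silicon cis to the side chain. Ipso-iododesilylation with retention (N-iodosuccinimide, MeCN, 0 °C) gives the (Z)-vinyl iodide F3. Iodine–lithium exchange (t-BuLi) and addition to 13 give the hydroxycyclobutenone F4, in which the side chain is cis to the four-membered ring, so A(1,3) strain again fixes the reactive rotamer. Thermolysis of F4 as in step 8 should give 18 directly.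

Step 6. Over-bromination, ring contraction or polymerisation of the strained diones may erode the bromination–dehydrobromination sequence. The fallback replaces starting material 10: it sets out from commercial diisopropyl squarate (3,4-diisopropoxycyclobut-3-ene-1,2-dione) and comes back at 13. Twofold 1,2-reduction with i-Bu2AlH (THF, −78 °C) should give 3,4-diisopropoxycyclobut-3-ene-1,2-diol F5. Aqueous HCl then ionises each allylic hydroxyl group in turn, with capture of water at the alkoxy-bearing terminus and loss of propan-2-ol, to unveil both carbonyl groups of 13.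

Further compounds

F1 | step 8 | lithium dienolate of (6R)-6-allyl-6-R*-5-(trimethylsilyl)cyclohex-2-ene-1,4-dione (C4 oxygen) | C=CC[C@]1([C@H](C)[C@@H](O[Si](C)(C)C(C)(C)C)c2cc(OC)c(OC)c(OC)c2)C([Si](C)(C)C)=C(O[Li])C=CC1=O
F2 | step 5 | (Z)-2-R*-1-(trimethylsilyl)penta-1,4-diene, silicon cis to side chain | C=CC/C(=C/[Si](C)(C)C)[C@H](C)[C@@H](O[Si](C)(C)C(C)(C)C)c1cc(OC)c(OC)c(OC)c1
F3 | step 5 | (Z)-1-iodo-2-R*-penta-1,4-diene, iodine cis to side chain | C=CC/C(=C/I)[C@H](C)[C@@H](O[Si](C)(C)C(C)(C)C)c1cc(OC)c(OC)c(OC)c1
F4 | step 5 | 4-hydroxy-4-[(1Z)-2-R*-penta-1,4-dien-1-yl]cyclobut-2-en-1-one, carbinol epimers | C=CC/C(=C/C1(O)C=CC1=O)[C@H](C)[C@@H](O[Si](C)(C)C(C)(C)C)c2cc(OC)c(OC)c(OC)c2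
F5 | step 6 | 3,4-diisopropoxycyclobut-3-ene-1,2-diol | CC(C)OC1=C(OC(C)C)C(O)C1O
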